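**Assumption:** the target SMILES has no stereodescriptor and the molecule has no stereocentre; the hindered biaryl axis is unspecified, so it is formed without control and no step has to set or preserve configuration.

## Retrosynthetic overview
1. Target ⇐ global hydrogenolysis of a perbenzylated triaryl (8 benzyl ethers, 2 benzyl esters, free CO2H on the central ring B).
2. Biaryl C–C bond (ring B–ring C) ⇐ Ru-catalysed, carboxylate-directed ortho C–H arylation of the ring A–B diaryl ether acid with a ring C 2-bromogallate ester (last skeletal bond).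
3. Diaryl ether C–O bond (ring A–ring B) ⇐ Cu-catalysed Ullmann coupling of 2-bromo-tribenzylgallic acid with the ring A phenol.
4. Rings B and C ⇐ one tribenzylgallic acid built from 4-bromophenol (iodination, Cu C–O coupling, Li/CO2); ring A ⇐ catechol (formylation, bromination, Baeyer–Villiger, Pd carbonylation).
5. No ring is constructed; the three benzene rings come from the starting phenols and are joined A–B first, then B–C.

## Route

**Step 1**
Reactants: 1, 4-bromophenol
Product: 2, 4-bromo-2,6-diiodophenol
Conditions: I2, 30% aq H2O2, H2O, 50 °C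
Reagents that add atoms: iodine, II
Why: Electrophilic aromatic iodination; OH directs to both ortho positions and the para position is blocked by Br.

**Step 2**
Reactants: 2, 4-bromo-2,6-diiodophenol
Product: 3, 2-(benzyloxy)-5-bromo-1,3-diiodobenzene
Conditions: BnBr, K2CO3, DMF, 60 °C
Reagents that add atoms: benzyl bromide, BrCc1ccccc1
Why: Williamson etherification of an acidic phenol; the aryl halides are inert.

**Step 3**
Reactants: 3, 2-(benzyloxy)-5-bromo-1,3-diiodobenzene
Product: 4, 1,2,3-tris(benzyloxy)-5-bromobenzene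
Conditions: BnOH (6 equiv), CuI (10 mol%), 3,4,7,8-Me4-phenanthroline (20 mol%), Cs2CO3, toluene, 90 °C
Reagents that add atoms: benzyl alcohol, OCc1ccccc1
Why: Ullmann-type Cu-catalysed C–O coupling of aryl iodides with an alcohol; C–I reacts much faster than C–Br at 90 °C, so the bromide is kept for step 4.

**Step 4**
Reactants: 4, 1,2,3-tris(benzyloxy)-5-bromobenzene
Product: 5, 3,4,5-tris(benzyloxy)benzoic acid
Conditions: n-BuLi, THF, −78 °C; CO2 (g); aq HCl
Reagents that add atoms: carbon dioxide, O=C=O
Why: Br–Li exchange at −78 °C is faster than benzylic deprotonation, and the aryllithium is trapped by CO2 (carboxylation).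

**Step 5**
Reactants: 5, 3,4,5-tris(benzyloxy)benzoic acid
Product: 6, 2-bromo-3,4,5-tris(benzyloxy)benzoic acid
Conditions: NBS (1.05 equiv), MeCN, 0 °C to rt, dark
Reagents that add atoms: N-bromosuccinimide, O=C1CCC(=O)N1Br
Why: Electrophilic aromatic bromination at one of the two equivalent free ring positions; the free acid without base avoids ipso bromodecarboxylation and one equivalent limits dibromination.

**Step 6**
Reactants: 6, 2-bromo-3,4,5-tris(benzyloxy)benzoic acid
Product: 7, benzyl 2-bromo-3,4,5-tris(benzyloxy)benzoate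
Conditions: BnBr, K2CO3, DMF, rt
Reagents that add atoms: benzyl bromide, BrCc1ccccc1
Why: SN2 O-alkylation of the carboxylate gives the ring C coupling partner.

**Step 7**
Reactants: 8, catechol
Product: 9, 2,3-dihydroxybenzaldehyde
Conditions: MgCl2, Et3N, (CH2O)n (limiting), MeCN, reflux; aq HCl
Reagents that add atoms: paraformaldehyde (formaldehyde), C=O
Why: Mg-mediated ortho-formylation of phenols (Casnati–Skattebøl); the magnesium phenoxide delivers formaldehyde only ortho to OH, and limiting formaldehyde keeps it to mono-formylation.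

**Step 8**
Reactants: 9, 2,3-dihydroxybenzaldehyde
Product: 10, 5-bromo-2,3-dihydroxybenzaldehyde
Conditions: Br2 (1.0 equiv), NaOAc, AcOH, rt
Reagents that add atoms: bromine, BrBr
Why: Electrophilic aromatic bromination; C5 is para to the 2-OH and meta to CHO, so both groups direct there.

**Step 9**
Reactants: 10, 5-bromo-2,3-dihydroxybenzaldehyde
Product: 11, 2,3-bis(benzyloxy)-5-bromobenzaldehyde
Conditions: BnBr (2.3 equiv), K2CO3, DMF, 60 °C
Reagents that add atoms: benzyl bromide, BrCc1ccccc1
Why: Williamson etherification of both phenols; done before the oxidation so the three oxygens end up differentiated.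

**Step 10**
Reactants: 11, 2,3-bis(benzyloxy)-5-bromobenzaldehyde
Product: 12, 2,3-bis(benzyloxy)-5-bromophenol
Conditions: mCPBA, CH2Cl2, rt; then K2CO3, MeOH, rt
Reagents that add atoms: mCPBA, O=C(OO)c1cccc(Cl)c1 (supplies the phenol O; the formyl carbon is lost as formate)
Why: Baeyer–Villiger (Dakin-type) oxidation; the electron-rich ortho-alkoxy aryl group migrates to give the aryl formate, which is methanolysed to the single free phenol.

**Step 11**
Reactants: 12, 2,3-bis(benzyloxy)-5-bromophenol
Product: 13, benzyl 3,4-bis(benzyloxy)-5-hydroxybenzoate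
Conditions: Pd(OAc)2 (3 mol%), Xantphos (6 mol%), CO (1 atm), BnOH (5 equiv), Et3N, toluene, 90 °C
Reagents that add atoms: carbon monoxide, [C-]#[O+]; benzyl alcohol, OCc1ccccc1
Why: Pd-catalysed alkoxycarbonylation of the aryl bromide; excess BnOH outcompetes the hindered phenol for the acyl-Pd intermediate.

**Step 12**
Reactants: 6, 2-bromo-3,4,5-tris(benzyloxy)benzoic acid; 13, benzyl 3,4-bis(benzyloxy)-5-hydroxybenzoate
Product: 14, 3,4,5-tris(benzyloxy)-2-{2,3-bis(benzyloxy)-5-[(benzyloxy)carbonyl]phenoxy}benzoic acid
Conditions: CuI (20 mol%), Cs2CO3 (3 equiv), pyridine, dry DMF, 110 °C, Ar; aq HCl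
Reagents that add atoms: none
Why: Ullmann (Hurtley-type) Cu-catalysed diaryl ether synthesis; the ortho-carboxylate binds copper and accelerates substitution of the adjacent bromide, and benzyl ethers and esters are stable to Cs2CO3 in dry DMF.

**Step 13**
Reactants: 14, the diaryl ether acid; 7, benzyl 2-bromo-3,4,5-tris(benzyloxy)benzoate (1.5 equiv)
Product: 15, 3,4,5-tris(benzyloxy)-2-{2,3-bis(benzyloxy)-5-[(benzyloxy)carbonyl]phenoxy}-6-{2,3,4-tris(benzyloxy)-6-[(benzyloxy)carbonyl]phenyl}benzoic acid (racemic at the axis)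
Conditions: [RuCl2(p-cymene)]2 (5 mol%), PEt3·HBF4 (10 mol%), K2CO3 (2.5 equiv), dry NMP, 110 °C, Ar; aq HCl
Reagents that add atoms: none
Why: Proposed new method: carboxylate-assisted (CMD) ruthenation of the only remaining ortho C–H of 14 gives a five-membered ruthenacycle, oxidative addition of 7 is assisted by chelation of its ortho ester carbonyl, and the crowded diaryl-Ru species reductively eliminates with relief of strain; the closest known reaction is Ru(II)-catalysed carboxylate-directed ortho-arylation of benzoic acids with unhindered or mono-ortho-substituted aryl bromides, and what is new is the 2,6-disubstituted aryl bromide and the tetra-ortho-substituted, hexa-oxygenated biaryl it forms.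

**Step 14**
Reactants: 15, the perbenzylated triaryl acid
Product: 16, sanguisorbic acid, 2-(5-carboxy-2,3-dihydroxyphenoxy)-6-(6-carboxy-2,3,4-trihydroxyphenyl)-3,4,5-trihydroxybenzoic acid
Conditions: H2 (1 atm), 10% Pd/C, THF, rt; filter under Ar, evaporate below 25 °C
Reagents that add atoms: none
Why: Hydrogenolysis cleaves all eight benzyl ethers and both benzyl esters; neutral, aprotic, room-temperature conditions avoid the acid- or heat-promoted lactonisation of the ortho-hydroxy biaryl acids to the dilactone.

## Compound list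
1 | 4-bromophenol | Oc1ccc(Br)cc1 | starting material
2 | 4-bromo-2,6-diiodophenol | Oc1c(I)cc(Br)cc1I | intermediate
3 | 2-(benzyloxy)-5-bromo-1,3-diiodobenzene | Brc1cc(I)c(OCc2ccccc2)c(I)c1 | intermediate
4 | 1,2,3-tris(benzyloxy)-5-bromobenzene | Brc1cc(OCc2ccccc2)c(OCc2ccccc2)c(OCc2ccccc2)c1 | intermediate
5 | 3,4,5-tris(benzyloxy)benzoic acid | OC(=O)c1cc(OCc2ccccc2)c(OCc2ccccc2)c(OCc2ccccc2)c1 | intermediate
6 | 2-bromo-3,4,5-tris(benzyloxy)benzoic acid | OC(=O)c1cc(OCc2ccccc2)c(OCc2ccccc2)c(OCc2ccccc2)c1Br | intermediate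
7 | benzyl 2-bromo-3,4,5-tris(benzyloxy)benzoate | O=C(OCc1ccccc1)c1cc(OCc2ccccc2)c(OCc2ccccc2)c(OCc2ccccc2)c1Br | intermediate
8 | catechol | Oc1ccccc1O | starting material
9 | 2,3-dihydroxybenzaldehyde | O=Cc1cccc(O)c1O | intermediate
10 | 5-bromo-2,3-dihydroxybenzaldehyde | O=Cc1cc(Br)cc(O)c1O | intermediate
11 | 2,3-bis(benzyloxy)-5-bromobenzaldehyde | O=Cc1cc(Br)cc(OCc2ccccc2)c1OCc1ccccc1 | intermediate
12 | 2,3-bis(benzyloxy)-5-bromophenol | Oc1cc(Br)cc(OCc2ccccc2)c1OCc1ccccc1 | intermediate
13 | benzyl 3,4-bis(benzyloxy)-5-hydroxybenzoate | O=C(OCc1ccccc1)c1cc(O)c(OCc2ccccc2)c(OCc2ccccc2)c1 | intermediate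
14 | 3,4,5-tris(benzyloxy)-2-{2,3-bis(benzyloxy)-5-[(benzyloxy)carbonyl]phenoxy}benzoic acid | OC(=O)c1cc(OCc2ccccc2)c(OCc2ccccc2)c(OCc2ccccc2)c1Oc1cc(C(=O)OCc2ccccc2)cc(OCc2ccccc2)c1OCc1ccccc1 | intermediate
15 | 3,4,5-tris(benzyloxy)-2-{2,3-bis(benzyloxy)-5-[(benzyloxy)carbonyl]phenoxy}-6-{2,3,4-tris(benzyloxy)-6-[(benzyloxy)carbonyl]phenyl}benzoic acid | OC(=O)c1c(Oc2cc(C(=O)OCc3ccccc3)cc(OCc3ccccc3)c2OCc2ccccc2)c(OCc2ccccc2)c(OCc2ccccc2)c(OCc2ccccc2)c1-c1c(C(=O)OCc2ccccc2)cc(OCc2ccccc2)c(OCc2ccccc2)c1OCc1ccccc1 | intermediate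
16 | sanguisorbic acid | O=C(O)c1cc(O)c(O)c(Oc2c(O)c(O)c(O)c(-c3c(C(=O)O)cc(O)c(O)c3O)c2C(=O)O)c1 | target

## Summary
Total step count: 14.
Longest linear sequence: 8 steps (1→2→3→4→5→6→14→15→16; the ring C branch through 7 and the ring A branch 8→13 are also 8).

Steps most likely to fail:
- **Step 13 (proposed new C–H arylation).** The tetra-ortho-substituted biaryl may not form, or the 2,6-disubstituted acid may decarboxylate. Fallback with known chemistry: build the biaryl first by classical Ullmann homocoupling of 7 (Cu bronze, DMF, heat) to the symmetric dibenzyl hexakis(benzyloxy)diphenate. Then desymmetrise by NBS monobromination at the one free position ortho to an ester, form the ether by Cu-mediated Ullmann coupling with 13, and hydrogenolyse.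
- **Step 12 (hindered Ullmann etherification).** Fallback: reverse the polarity. Convert 13 to its aryl boronate (Tf2O, then Pd-catalysed Miyaura borylation). Convert 6 to the salicylic acid (Cu-catalysed hydroxylation of the o-bromobenzoic acid) and protect it as the allyl ester. Join the two by Chan–Lam O-arylation (Cu(OAc)2, pyridine, air, rt), then remove the allyl group with Pd(0) to return to acid 14.
- **Step 3 (double Cu-catalysed benzyloxylation of a hindered diiodide).** Fallback: avoid C–O coupling altogether. Duff diformylation of 4-bromophenol (HMTA, TFA) gives 5-bromo-2-hydroxyisophthalaldehyde; double Dakin oxidation (H2O2) gives 5-bromopyrogallol; tribenzylation (BnBr, K2CO3) gives 4.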